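**Retrosynthetic overview**
- Target ⇒ open-chain (6R) tertiary hydroperoxide carrying an (E)-2-methyl enoate: cut O–C3 (intramolecular peroxy-oxa-Michael addition; closes the 1,2-dioxane and sets C3 and C2).
- Hydroperoxy enoate ⇒ diene ester with a 1,1-disubstituted alkene: cut C6–O (Markovnikov hydroperoxidation; sets C6).
- Diene ester ⇒ γ,δ-unsaturated aldehyde + α-methyl stabilised ylide (Wittig, E-enoate).
- Aldehyde ⇒ 2-substituted allylic alcohol + ethyl vinyl ether (Claisen); allylic alcohol ⇒ (2E,6E)-farnesyl bromide + methallyl alcohol dianion.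
- Ring order: one ring only, the 1,2-dioxane, closed in the last step.

Assumption: the sense of induction in steps 4 and 5 cannot be predicted with certainty; in step 4 the ligand enantiomer is chosen to give the product shown; in step 5 the catalyst enantiomer named is the one assumed to give the product shown, and its mirror image is used if the opposite sense is found.

**Step 1**
Reactants: 1 (2E,6E)-farnesyl bromide; 2 2-methylprop-2-en-1-ol (methallyl alcohol)
Product: 4 (5E,9E)-6,10,14-trimethyl-2-methylidenepentadeca-5,9,13-trien-1-ol, via dilithiated methallyl alcohol 3 (not isolated)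
Conditions: 2 (3 equiv), n-BuLi (2.1 equiv per 2), TMEDA, Et2O–hexane, 0 °C → rt, 20 h; then 1, THF, −78 °C → rt; H2O
Reagents that add atoms: none
Why: Alkoxide-directed allylic lithiation gives the O,C-dianion, whose carbon end displaces the primary allylic bromide by SN2 (dianion alkylation); the E,E-alkenes are untouched and no stereocentre is formed.

**Step 2**
Reactants: 4 (5E,9E)-6,10,14-trimethyl-2-methylidenepentadeca-5,9,13-trien-1-ol; 5 ethyl vinyl ether
Product: 7 (7E,11E)-8,12,16-trimethyl-4-methylideneheptadeca-7,11,15-trienal, via allyl vinyl ether 6 (not isolated)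
Conditions: 5 (solvent), Hg(OAc)2 (10 mol %), reflux, 16 h; evaporate; toluene, 140 °C, sealed tube, 6 h
Reagents that add atoms: none
Why: Hg(OAc)2-catalysed vinyl transfer gives the allyl vinyl ether, which undergoes the thermal [3,3]-sigmatropic Claisen rearrangement to the γ,δ-unsaturated aldehyde; the new alkene is 1,1-disubstituted, so no stereo-element arises.

**Step 3**
Reactants: 7 (7E,11E)-8,12,16-trimethyl-4-methylideneheptadeca-7,11,15-trienal; 8 methyl 2-(triphenylphosphoranylidene)propanoate
Product: 9 methyl (2E,9E,13E)-2,10,14,18-tetramethyl-6-methylidenenonadeca-2,9,13,17-tetraenoate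
Conditions: toluene, 80 °C, 12 h
Reagents that add atoms: none
Why: Wittig olefination with the α-methyl stabilised ylide is E-selective (about 95:5) and gives the (2E)-2-methyl enoate; the isolated alkenes do not react.

**Step 4**
Reactants: 9 methyl (2E,9E,13E)-2,10,14,18-tetramethyl-6-methylidenenonadeca-2,9,13,17-tetraenoate
Product: 10 methyl (2E,6R,9E,13E)-6-hydroperoxy-2,6,10,14,18-pentamethylnonadeca-2,9,13,17-tetraenoate
Conditions: H2O2 (anhydrous, 1 M in Et2O, 5 equiv), Co(L*) (5 mol %; L* = trans-N,N′-bis(3,5-di-tert-butylsalicylidene)cyclohexane-1,2-diaminate as the single enantiomer that delivers (6R)-10, divalent cobalt), 1-fluoro-2,4,6-trimethylpyridinium triflate (1.3 equiv), (HMe2Si)2O (1.2 equiv), PhCF3, −20 °C, 12 h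
Reagents that add atoms: hydrogen peroxide, OO
Why: Proposed new method: enantioselective radical–polar crossover Markovnikov hydroperoxidation. The cobalt hydride formed from the chiral cobalt salen complex, the N-fluoropyridinium oxidant and the silane transfers a hydrogen atom only to the unhindered CH2 terminus of the 1,1-disubstituted alkene; the trisubstituted alkenes and the β-substituted enoate react far more slowly with bulky cobalt hydrides, and the C6 radical has no 5-exo or 6-endo cyclisation open to it. The tertiary radical is captured by the chiral complex and oxidised to a cationic alkylcobalt species (tetravalent cobalt) or its tight ion pair. H2O2 then attacks C6 on the face left open by the stepped ligand and loses a proton, so methyl and the long chain are told apart in the chiral pocket and C6 is set as R. An er near 80:20 is enough, because step 5 turns 6S material into a separable diastereomer. Closest known reaction type: cobalt–salen HAT/radical-polar crossover hydroalkoxylation and hydration of unactivated alkenes, including enantioselective ring-forming versions, and Mukaiyama–Isayama silylperoxidation.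

**Step 5**
Reactants: 10 methyl (2E,6R,9E,13E)-6-hydroperoxy-2,6,10,14,18-pentamethylnonadeca-2,9,13,17-tetraenoate
Product: 11 methyl (2R)-2-[(3S,6R)-6-methyl-6-[(3E,7E)-4,8,12-trimethyltrideca-3,7,11-trien-1-yl]-1,2-dioxan-3-yl]propanoate
Conditions: N-[(S)-3,3-dimethyl-1-[tris(4-methoxyphenyl)phosphoranylideneamino]butan-2-yl]-N′-[3,5-bis(trifluoromethyl)phenyl]urea (10 mol %, pre-formed from its azide, no free phosphine), toluene, −20 → 0 °C, 24–48 h; AcOH quench; chromatography
Reagents that add atoms: none
Why: Proposed new method: catalyst-controlled intramolecular peroxy-oxa-Michael addition with enantioselective protonation. The strongly basic iminophosphorane deprotonates the hydroperoxide (pKa about 12) to a tight chiral ion pair while the urea N–H groups bind and activate the enoate carbonyl. The peroxide oxygen adds 6-exo-trig through a chair transition state (new side chain equatorial) to the enoate face that gives 3S. The ester enolate is then protonated inside the ion pair by the iminophosphoranium N–H on the face that gives 2R (2,3-syn). C6 is untouched, so (6R)-10 gives the 3,6-trans product and any (6S)-10 gives the 3,6-cis diastereomer, which chromatography removes; the enantiomeric purity of 11 is therefore the product of both selections. Closest known reaction type: bifunctional iminophosphorane-catalysed enantioselective intramolecular oxa-Michael addition of alcohols to α,β-unsaturated esters, and the racemic amine/fluoro-alcohol peroxy-Michael closure of 1,2-dioxanes.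

**Compound list**
1 | (2E,6E)-1-bromo-3,7,11-trimethyldodeca-2,6,10-triene (farnesyl bromide) | BrC/C=C(\C)CC/C=C(\C)CCC=C(C)C | starting material
2 | 2-methylprop-2-en-1-ol (methallyl alcohol) | C=C(C)CO | starting material
3 | dilithiated methallyl alcohol (lithium 2-(lithiomethyl)prop-2-en-1-olate) | [Li]CC(=C)CO[Li] | intermediate
4 | (5E,9E)-6,10,14-trimethyl-2-methylidenepentadeca-5,9,13-trien-1-ol | OCC(=C)CC/C=C(\C)CC/C=C(\C)CCC=C(C)C | intermediate
5 | ethyl vinyl ether | C=COCC | starting material
6 | (5E,9E)-2-[(ethenyloxy)methyl]-6,10,14-trimethylpentadeca-1,5,9,13-tetraene (allyl vinyl ether) | C=COCC(=C)CC/C=C(\C)CC/C=C(\C)CCC=C(C)C | intermediate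
7 | (7E,11E)-8,12,16-trimethyl-4-methylideneheptadeca-7,11,15-trienal | O=CCCC(=C)CC/C=C(\C)CC/C=C(\C)CCC=C(C)C | intermediate
8 | methyl 2-(triphenylphosphoranylidene)propanoate | COC(=O)C(C)=P(c1ccccc1)(c1ccccc1)c1ccccc1 | starting material
9 | methyl (2E,9E,13E)-2,10,14,18-tetramethyl-6-methylidenenonadeca-2,9,13,17-tetraenoate | COC(=O)/C(C)=C/CCC(=C)CC/C=C(\C)CC/C=C(\C)CCC=C(C)C | intermediate
10 | methyl (2E,6R,9E,13E)-6-hydroperoxy-2,6,10,14,18-pentamethylnonadeca-2,9,13,17-tetraenoate | COC(=O)/C(C)=C/CC[C@@](C)(CC/C=C(\C)CC/C=C(\C)CCC=C(C)C)OO | intermediate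
11 | methyl (2R)-2-[(3S,6R)-6-methyl-6-[(3E,7E)-4,8,12-trimethyltrideca-3,7,11-trien-1-yl]-1,2-dioxan-3-yl]propanoate | COC(=O)[C@H](C)[C@@H]1CC[C@@](C)(CC/C=C(\C)CC/C=C(\C)CCC=C(C)C)OO1 | target

Total step count: 5. Longest linear sequence: 5 steps (from 1 or 2).

**Three steps most likely to fail**

Step 4 (proposed new step). Risks: the cobalt catalyst may decompose H2O2; discrimination of methyl from a CH2CH2 chain at a tertiary centre may be weak; some hydrogen-atom transfer to trisubstituted alkenes may occur. The fallback uses known chemistry and trades ionic capture for radical oxygen trapping without stereocontrol; it sets out from 9 and comes back at 10. Compound 9 is treated with Co(thd)2 (thd = 2,2,6,6-tetramethylheptane-3,5-dionate), O2 and Et3SiH in ClCH2CH2Cl at rt (Mukaiyama–Isayama silylperoxidation, stopped near 60% conversion to spare the trisubstituted alkenes). This gives the racemic triethylsilyl peroxide F1. HCl (cat.) in MeOH at 0 °C removes silicon and returns 10 as a 1:1 mixture with its 6S enantiomer F2. Step 5 then converts F2 into the 3,6-cis dioxane F3, a diastereomer of 11 removed by HPLC. Compound 11 is still obtained as one enantiomer, at no more than half the yield.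

Step 5 (proposed new step). Risks: the trisubstituted enoate is a poor acceptor; the strong base may cleave the product by Kornblum–DeLaMare fragmentation; control of the C2 protonation may be incomplete. The fallback uses known chemistry and gives up catalyst control for substrate control plus separation and recycling; it sets out from 10 and comes back at 11. Et2NH (0.3 equiv) in CF3CH2OH at rt closes the ring (the known amine/fluoro-alcohol peroxy-Michael cyclisation). It gives 11 together with its C2 epimer F4, the 3,6-cis isomer F5 and the cis C2 epimer F6. Compound 11 is isolated by HPLC, and F4 to F6 are returned to the mixture by DBU-mediated retro-Michael and re-closure. The enantiomeric purity of 11 is then that of 10 from step 4.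

Step 1. Risks: incomplete dianion formation, and SN2′ or elimination with the allylic bromide. The fallback replaces the dianion by the acetoacetic ester route and a ketone methylenation; it sets out from 1 and comes back at 7. Compound 1 alkylates ethyl acetoacetate (NaOEt, EtOH) to the β-keto ester F7. Aqueous NaOH with heating, then acid, saponifies and decarboxylates it to (5E,9E)-farnesylacetone F8. LiN(i-Pr)2 in THF at −78 °C forms the methyl-side enolate, which ethyl bromoacetate (DMPU) alkylates to the γ-keto ester F9. Ph3P=CH2 in THF at 0 °C converts the ketone into the 4-methylidene ester F10, and i-Bu2AlH in CH2Cl2 at −78 °C gives 7.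

**Further compounds**
F1 | step 4 | methyl (2E,9E,13E)-2,6,10,14,18-pentamethyl-6-(triethylsilylperoxy)nonadeca-2,9,13,17-tetraenoate (racemic at C6) | COC(=O)/C(C)=C/CCC(C)(CC/C=C(\C)CC/C=C(\C)CCC=C(C)C)OO[Si](CC)(CC)CC
F2 | step 4 | methyl (2E,6S,9E,13E)-6-hydroperoxy-2,6,10,14,18-pentamethylnonadeca-2,9,13,17-tetraenoate | COC(=O)/C(C)=C/CC[C@](C)(CC/C=C(\C)CC/C=C(\C)CCC=C(C)C)OO
F3 | step 4 | methyl (2R)-2-[(3S,6S)-6-methyl-6-[(3E,7E)-4,8,12-trimethyltrideca-3,7,11-trien-1-yl]-1,2-dioxan-3-yl]propanoate | COC(=O)[C@H](C)[C@@H]1CC[C@](C)(CC/C=C(\C)CC/C=C(\C)CCC=C(C)C)OO1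
F4 | step 5 | methyl (2S)-2-[(3S,6R)-6-methyl-6-[(3E,7E)-4,8,12-trimethyltrideca-3,7,11-trien-1-yl]-1,2-dioxan-3-yl]propanoate | COC(=O)[C@@H](C)[C@@H]1CC[C@@](C)(CC/C=C(\C)CC/C=C(\C)CCC=C(C)C)OO1
F5 | step 5 | methyl (2R)-2-[(3R,6R)-6-methyl-6-[(3E,7E)-4,8,12-trimethyltrideca-3,7,11-trien-1-yl]-1,2-dioxan-3-yl]propanoate | COC(=O)[C@H](C)[C@H]1CC[C@@](C)(CC/C=C(\C)CC/C=C(\C)CCC=C(C)C)OO1
F6 | step 5 | methyl (2S)-2-[(3R,6R)-6-methyl-6-[(3E,7E)-4,8,12-trimethyltrideca-3,7,11-trien-1-yl]-1,2-dioxan-3-yl]propanoate | COC(=O)[C@@H](C)[C@H]1CC[C@@](C)(CC/C=C(\C)CC/C=C(\C)CCC=C(C)C)OO1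
F7 | step 1 | ethyl (4E,8E)-2-acetyl-5,9,13-trimethyltetradeca-4,8,12-trienoate (racemic) | CCOC(=O)C(C(C)=O)C/C=C(\C)CC/C=C(\C)CCC=C(C)C
F8 | step 1 | (5E,9E)-6,10,14-trimethylpentadeca-5,9,13-trien-2-one (farnesylacetone) | CC(=O)CC/C=C(\C)CC/C=C(\C)CCC=C(C)C
F9 | step 1 | ethyl (7E,11E)-8,12,16-trimethyl-4-oxoheptadeca-7,11,15-trienoate | CCOC(=O)CCC(=O)CC/C=C(\C)CC/C=C(\C)CCC=C(C)C
F10 | step 1 | ethyl (7E,11E)-8,12,16-trimethyl-4-methylideneheptadeca-7,11,15-trienoate | CCOC(=O)CCC(=C)CC/C=C(\C)CC/C=C(\C)CCC=C(C)C
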